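**Retrosynthetic overview**
1. The imidazole (the only ring) is formed last, by a redox-neutral formal [3+2] union of an internal alkyne (the C4–C5 unit with both carbon substituents) and an amidoxime (the N–C2–N unit carrying the acetoxybutyl chain). One C–O bond is made first, then two C–N bonds; the amidoxime N–O bond is the built-in oxidant.
2. Alkyne ⇒ 3,4-dimethoxyphenethyl bromide + 1-propynyllithium (acetylide alkylation).
3. Amidoxime ⇒ 4-cyanobutyl acetate + hydroxylamine; nitrile ⇒ 5-chloropentanenitrile + potassium acetate.
4. Either orientation of the annulation gives the same product, because the 4- and 5-positions of an N–H imidazole exchange by tautomerism.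

Assumption: the target has no stereocentre and no stereogenic double bond, so it is achiral and needs no stereocontrol; the two N–H tautomers of the imidazole are one compound.

**Step 1**
Reactants: 1 4-(2-bromoethyl)-1,2-dimethoxybenzene; 2 1-propynyllithium
Product: 3 1,2-dimethoxy-4-(pent-3-yn-1-yl)benzene
Conditions: 2 (1.3 equiv), THF/DMPU (4:1), −20 °C → rt, 12 h
Reagents that add atoms: 1-propynyllithium, CC#C[Li]
Why: Acetylide alkylation (SN2) of a primary bromide, with the dipolar aprotic co-solvent favouring substitution over E2 to the styrene; no stereocentre is formed.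

**Step 2**
Reactants: 4 5-chloropentanenitrile; 5 potassium acetate
Product: 6 4-cyanobutyl acetate
Conditions: KOAc (1.5 equiv), NaI (10 mol%), DMF, 80 °C, 12 h
Reagents that add atoms: potassium acetate, CC(=O)[O-].[K+]
Why: Finkelstein-assisted SN2 displacement of a primary chloride by acetate, to which the nitrile is inert.

**Step 3**
Reactants: 6 4-cyanobutyl acetate; 7 hydroxylamine
Product: 8 (Z)-5-amino-5-(hydroxyimino)pentyl acetate
Conditions: 50 wt% aq. NH2OH (1.2 equiv), EtOH, rt → 40 °C, 16 h
Reagents that add atoms: hydroxylamine, NO
Why: Nucleophilic addition of hydroxylamine to the nitrile (amidoxime formation) under mild, base-free conditions that leave the primary acetate intact, giving the thermodynamically preferred Z-amidoxime.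

**Step 4**
Reactants: 3 1,2-dimethoxy-4-(pent-3-yn-1-yl)benzene; 8 (Z)-5-amino-5-(hydroxyimino)pentyl acetate
Product: 13 O-acetylcypholophine, via O-alkenyl amidoxime 9 (not isolated), via isomeric O-alkenyl amidoxime 10 (not isolated), via alpha-amidino ketone 11 (not isolated), via isomeric alpha-amidino ketone 12 (not isolated)
Conditions: 8 (2.0 equiv), (IPr)AuNTf2 (5 mol%; IPr = 1,3-bis(2,6-diisopropylphenyl)imidazol-2-ylidene), 4 Å MS, 1,4-dioxane (1 M), 60 °C, 6 h; then 120 °C, 4 h
Reagents that add atoms: none
Why: Proposed new method: a cationic monovalent-gold catalyst π-activates the unactivated internal alkyne for anti-attack by the α-effect oxime oxygen of 8, and protodeauration gives the O-alkenyl amidoximes 9 and 10 (C–O bond formation); on heating, their N–H tautomers (3-aza-4-oxa-1,5-dienes) undergo a [3,3]-sigmatropic shift that breaks the weak N–O bond as internal oxidant and forms the first ring C–N bond, giving the α-amidino ketones 11 and 12, which cyclodehydrate (second C–N bond) to the aromatic imidazole, both regioisomeric series converging on 13 through N–H tautomerism; the closest known reactions are the thermal imidazole synthesis from amidoximes and propiolates (activated alkynes only), the Trofimov-type O-vinyl oxime rearrangement, and gold-catalysed hydroalkoxylation of internal alkynes.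

**Compound list**
1 | 4-(2-bromoethyl)-1,2-dimethoxybenzene (3,4-dimethoxyphenethyl bromide) | COc1ccc(CCBr)cc1OC | starting material
2 | 1-propynyllithium | CC#C[Li] | starting material
3 | 1,2-dimethoxy-4-(pent-3-yn-1-yl)benzene | CC#CCCc1ccc(OC)c(OC)c1 | intermediate
4 | 5-chloropentanenitrile | N#CCCCCCl | starting material
5 | potassium acetate | CC(=O)[O-].[K+] | starting material
6 | 4-cyanobutyl acetate (5-acetoxypentanenitrile) | CC(=O)OCCCCC#N | intermediate
7 | hydroxylamine (used as 50 wt% aqueous solution) | NO | starting material
8 | (Z)-5-amino-5-(hydroxyimino)pentyl acetate (5-acetoxy-N'-hydroxypentanimidamide) | CC(=O)OCCCC/C(N)=N/O | intermediate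
9 | 5-amino-5-({[(2Z)-5-(3,4-dimethoxyphenyl)pent-2-en-2-yl]oxy}imino)pentyl acetate (O-alkenyl amidoxime, oxygen on the methyl-bearing alkyne carbon; not isolated) | CC(=O)OCCCC/C(N)=N/O/C(C)=C\CCc1ccc(OC)c(OC)c1 | intermediate
10 | 5-amino-5-({[(3Z)-1-(3,4-dimethoxyphenyl)pent-3-en-3-yl]oxy}imino)pentyl acetate (regioisomeric O-alkenyl amidoxime; not isolated) | CC(=O)OCCCC/C(N)=N/O/C(CCc1ccc(OC)c(OC)c1)=C\C | intermediate
11 | 5-{[5-(3,4-dimethoxyphenyl)-2-oxopentan-3-yl]amino}-5-iminopentyl acetate (racemic, transient stereocentre lost on aromatisation; not isolated) | CC(=O)OCCCCC(=N)NC(CCc1ccc(OC)c(OC)c1)C(C)=O | intermediate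
12 | 5-{[5-(3,4-dimethoxyphenyl)-3-oxopentan-2-yl]amino}-5-iminopentyl acetate (racemic, transient stereocentre lost on aromatisation; not isolated) | CC(=O)OCCCCC(=N)NC(C)C(=O)CCc1ccc(OC)c(OC)c1 | intermediate
13 | O-acetylcypholophine, 4-{4-[2-(3,4-dimethoxyphenyl)ethyl]-5-methyl-1H-imidazol-2-yl}butyl acetate (achiral) | COc1ccc(CCc2nc(CCCCOC(C)=O)[nH]c2C)cc1OC | target

**Step count**
Total: 4 steps (convergent). Longest linear sequence: 3 steps (steps 2, 3, 4).

**Three steps most likely to fail**

Step 4 (the proposed new annulation) is the main risk. The basic amidoxime and the imidazole product can bind the gold cation. The electron-rich arene can attack the gold-activated alkyne intramolecularly, giving a dihydronaphthalene by hydroarylation. The water released can hydrate unreacted alkyne. The design counters these with excess amidoxime at high concentration, molecular sieves, and a low-temperature addition stage before the high-temperature rearrangement. Fallback with known chemistry, setting out from alkyne 3 and returning to the route at target 13: oxidise 3 with KMnO4 (acetone/water, NaHCO3, MgSO4, 0 °C → rt) to 1-(3,4-dimethoxyphenyl)pentane-3,4-dione F1. Condense F1 in a Debus–Radziszewski reaction with commercial tetrahydro-2H-pyran-2-ol (the lactol of 5-hydroxypentanal, OC1CCCCO1) and NH4OAc in MeOH (rt → 50 °C) to give cypholophine F2, the free alcohol. Acetylate F2 on oxygen with Ac2O/pyridine in CH2Cl2, followed by aqueous NaHCO3 work-up, to give 13. The unsymmetrical diketone poses no regiochemical problem, for the same tautomerism reason as in step 4.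

Step 1 can lose material by E2 elimination of the phenethyl bromide to 3,4-dimethoxystyrene under the basic acetylide. Fallback by polarity reversal, setting out from bromide 1 and returning at alkyne 3: convert 1 with Mg turnings in THF into [2-(3,4-dimethoxyphenyl)ethyl]magnesium bromide F3. Couple F3 with 1-bromoprop-1-yne (CC#CBr) under CuCl2 catalysis (3 mol%, THF, 0 °C) to give 3. The alkyl group is now the nucleophile, so base-induced elimination is no longer possible.

Step 3 may be slow for an aliphatic nitrile, and hydroxylamine may partly cleave the acetate to a hydroxamic acid. Fallback setting out from nitrile 6 and returning at amidoxime 8: convert 6 with O,O-diethyl dithiophosphoric acid and water (80 °C, acidic and ester-tolerant) into the thioamide 5-amino-5-thioxopentyl acetate F4. Treat F4 with 50 wt% aqueous NH2OH in EtOH at room temperature. The thiocarbonyl reacts with hydroxylamine far faster than the ester does and gives 8 with loss of hydrogen sulfide.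

**Further compounds**
F1 | step 4 | 1-(3,4-dimethoxyphenyl)pentane-3,4-dione | COc1ccc(CCC(=O)C(C)=O)cc1OC
F2 | step 4 | cypholophine, 4-{4-[2-(3,4-dimethoxyphenyl)ethyl]-5-methyl-1H-imidazol-2-yl}butan-1-ol | COc1ccc(CCc2nc(CCCCO)[nH]c2C)cc1OC
F3 | step 1 | [2-(3,4-dimethoxyphenyl)ethyl]magnesium bromide | COc1ccc(CC[Mg]Br)cc1OC
F4 | step 3 | 5-amino-5-thioxopentyl acetate | CC(=O)OCCCCC(N)=S
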